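**Plan**

1. Retrosynthesis: remove the acetates; cut the diene at C13–C14 (Stille) and C12=C13 (iodo-Wittig on a C12 lactol); take C5–H/C6–O and C7–OH back to a Δ5-en-7-one; open ring B at C5–C6 and C8–C9 in one cascade; then cut the allylic ether C–O, the allylic C12–O and C9–C10 (decarboxylative allylation).
2. Enabling feature: C6–C7–C8 with the C8 methyl is an acetoin unit. C8 (tertiary carbinol) adjoins C9, the γ-terminus of the allyl unit C9–C11–C12, and C6 adjoins C5, the carbonyl carbon of the non-enolisable 2,2,6,6-tetrasubstituted cyclohexanone (ring A). A [3,3] shift of an acetoin allyl-ether enolate therefore makes C8–C9, and the methyl ketone it releases condenses with C5.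
3. Forward order: ring A is bought; C10 is set first; the allyl terminus is oxidised and etherified with acetoin; the cascade builds ring B; reduction and hydroboration set C7, C6 and C5; lactone, lactol, Z-diene; acetylation. No protecting groups are used.
4. Stereochemistry: C10 from the chiral Pd catalyst; C8/C9 from the chair sigmatropic transition state and Felkin-type control by C10; C7 by hydride attack anti to the C8 methyl; C5/C6 by syn hydroboration anti to the C10 methyl; 12Z from a Stork–Zhao-type Wittig and a stereoretentive Stille coupling.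

Key step: step 5

Remark (assumption, step 2): the sense of induction of (S)-t-BuPHOX is taken as that known for 2-alkyl-2-allylcyclohexanones ((S)-ligand gives (S)-ketone); if it proves opposite, the (R)-ligand is used.
Remark: racemic acetoin is used, because its stereocentre is erased on enolisation in step 5; compound 9 is an inconsequential epimer pair.
Remark: labdane numbering (C1–C20) is used throughout. The target is the ent-labdane (5R,6S,7R,8R,9S,10R,12Z): trans-decalin; 5-H, 6-OAc, 8-OH and 9-H anti to the C10 methyl; 7-OAc, 8-CH3 and the C9 side chain syn to it.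

**Route**

Step 1
Reactants: 1 2,2,6-trimethylcyclohexan-1-one; 2 allyl chloroformate
Product: 4 allyl 2,6,6-trimethylcyclohex-1-en-1-yl carbonate, via lithium enolate 3 (not isolated)
Conditions: LiHMDS, THF, 0 °C; then TMEDA, 2, −78 °C → rt
Reagents that add atoms: none
Why: The only enolisable position of 1 gives a single tetrasubstituted lithium enolate, which the hard chloroformate acylates on oxygen (enol carbonate formation).

Step 2
Reactants: 4 allyl 2,6,6-trimethylcyclohex-1-en-1-yl carbonate
Product: 5 (S)-2-allyl-2,6,6-trimethylcyclohexan-1-one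
Conditions: Pd2(dba)3 (2.5 mol %), (S)-t-BuPHOX (6.25 mol %), THF, 25 °C
Reagents that add atoms: none
Why: Decarboxylative asymmetric Tsuji allylation: ionisation gives a Pd π-allyl/enolate pair and ligand-controlled C–C bond formation sets the C10 quaternary centre, regiospecifically because the enolate is generated in place.

Step 3
Reactants: 5 (S)-2-allyl-2,6,6-trimethylcyclohexan-1-one
Product: 6 (2E)-3-[(1S)-1,3,3-trimethyl-2-oxocyclohexyl]prop-2-en-1-yl acetate
Conditions: Pd(OAc)2 (10 mol %), 1,4-benzoquinone (2 equiv), DMSO/AcOH (1:1), 4 Å MS, 40 °C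
Reagents that add atoms: acetic acid CC(=O)O
Why: Pd(II)/DMSO-promoted linear allylic C–H acetoxylation: C–H cleavage at C9 gives a π-allyl-Pd species (C9–C11–C12) that acetate should open at the unhindered terminus C12, moving the double bond to C9=C11 with (E)-geometry.

Step 4
Reactants: 6 (2E)-3-[(1S)-1,3,3-trimethyl-2-oxocyclohexyl]prop-2-en-1-yl acetate; 7 acetoin (3-hydroxybutan-2-one)
Product: 9 3-{[(2E)-3-[(1S)-1,3,3-trimethyl-2-oxocyclohexyl]prop-2-en-1-yl]oxy}butan-2-one, via zinc alkoxide 8 (not isolated)
Conditions: 7 (1.5 equiv), Et2Zn (0.75 equiv), THF, 0 °C; then 6, Pd(OAc)2 (5 mol %), 2-(di-tert-butylphosphino)biphenyl (7.5 mol %), THF, rt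
Reagents that add atoms: none
Why: Tsuji–Trost allylic etherification with a zinc alkoxide as O-nucleophile: the π-allyl intermediate should be attacked at the less hindered C12 (C9 is neopentyl) with the (E)-geometry kept, and β-hydride elimination is impossible because C10 is quaternary.

Step 5
Reactants: 9 3-{[(2E)-3-[(1S)-1,3,3-trimethyl-2-oxocyclohexyl]prop-2-en-1-yl]oxy}butan-2-one
Product: 12 3-hydroxy-3,4a,8,8-tetramethyl-4-vinyl-4,4a,5,6,7,8-hexahydronaphthalen-2(3H)-one (Δ5-en-7-one; 8-OH anti, 8-CH3 and 9-vinyl syn to the C10 methyl), via rearranged ketol 10 (not isolated), via aldol adduct 11 (not isolated)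
Conditions: KH (2.5 equiv), THF (0.02 M), 0 → 25 °C; then t-BuOH (3 equiv), 50 °C; aqueous work-up
Reagents that add atoms: none
Why: KH converts 9 into the K+-chelated (Z)-enolate of the α-allyloxy ketone, which undergoes an anionic oxy-Claisen ([3,3]) shift through a chair transition state, forming C8–C9 and releasing the C7 methyl ketone and the C8 tertiary alkoxide (10). The same base then enolises the only remaining enolisable position (the acetyl CH3, C6) and closes ring B by a 6-(enolendo)-exo-trig aldol addition onto the non-enolisable ring-A ketone C5, and E1cB loss of water from 11 gives enone 12 (C5=C6). The closest known reaction types are the anionic oxy-Claisen rearrangement of α-allyloxy ketone enolates and the Robinson-type aldol condensation onto 2,2,6-trisubstituted cyclohexanones. C8 and C9 are set relative to each other by the chair (E-alkene: C10 substituent equatorial; chelated Z-enolate: O− pseudo-axial, CH3 pseudo-equatorial), which places the 8-OH and the 9-vinyl group syn along C7–C8–C9–C10 as the target requires. Their sense relative to C10 should follow a Felkin–Anh-type arrangement at the allylic quaternary centre, the new bond forming anti to the C10–C5 acyl bond with the C10 methyl outside and C1 inside. The step needs enolisation toward the alkoxy-bearing carbon; this is secured because only that enolate rearranges (irreversibly) while the methyl-side enolate merely equilibrates, and afterwards C8 is quaternary and C5 has no α-hydrogens, so C6 is the sole nucleophile for ring closure.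

Step 6
Reactants: 12 Δ5-en-7-one
Product: 13 3,4a,8,8-tetramethyl-4-vinyl-2,3,4,4a,5,6,7,8-octahydronaphthalene-2,3-diol (Δ5-ene-7,8-diol; 7-OH syn to the C10 methyl, trans to 8-OH)
Conditions: NaBH4, CeCl3·7H2O, MeOH, −40 °C
Reagents that add atoms: none
Why: Luche 1,2-reduction; hydride should attack the C7 carbonyl from the face anti to the pseudo-axial C8 methyl, so the new 7-OH is trans to the 8-OH.

Step 7
Reactants: 13 Δ5-ene-7,8-diol
Product: 15 4-(2-hydroxyethyl)-3,4a,8,8-tetramethyldecahydronaphthalene-1,2,3-triol (6,7,8,12-tetraol; 5-H and 6-OH anti to the C10 methyl), via bis-alkylborane 14 (not isolated)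
Conditions: BH3·THF (6 equiv), THF, 0 → 40 °C; then 3 M NaOH, 30 % H2O2, 0 °C → rt
Reagents that add atoms: hydrogen peroxide OO
Why: Double hydroboration–oxidation: boron adds to the terminal vinyl carbon C12 and, in a syn addition from the face anti to the C10 methyl and the C7 oxygen, to C6 of the Δ5 alkene; oxidation with retention gives the equatorial 6-OH and the trans ring fusion (precedent: 4,4-dimethyl-Δ5-steroids).

Step 8
Reactants: 15 6,7,8,12-tetraol
Product: 17 ent-6,7-dihydroxy-13,14,15,16-tetranorlabdano-12,8-lactone, via lactol 16 (not isolated)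
Conditions: TEMPO (0.2 equiv), PhI(OAc)2 (2.5 equiv), CH2Cl2, rt
Reagents that add atoms: none
Why: TEMPO/PhI(OAc)2 oxidises the primary alcohol selectively; the aldehyde is trapped by the tertiary 8-OH as a five-membered lactol, which is oxidised on to the trans-fused γ-lactone while the hindered secondary 6,7-diol is left (as in uronic-acid preparations).

Step 9
Reactants: 17 dihydroxy-lactone
Product: 16 the corresponding 12,8-lactol (anomer mixture)
Conditions: DIBAL-H (4 equiv), CH2Cl2, −78 °C; Rochelle salt
Reagents that add atoms: none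
Why: Partial reduction of a γ-lactone by DIBAL-H at low temperature stops at the aluminium hemiacetal (two equivalents are consumed by the free hydroxyls), which gives the lactol on work-up.

Step 10
Reactants: 16 lactol
Product: 18 (12Z)-13-iodo-14,15-dinor-ent-labd-12-ene-6,7,8-triol
Conditions: EtPPh3I, n-BuLi, THF, 0 °C; I2, −78 °C; NaHMDS, −78 → −20 °C; then 16, −78 → −20 °C (ylide in excess)
Reagents that add atoms: ethyltriphenylphosphonium iodide CC[P+](c1ccccc1)(c1ccccc1)c1ccccc1.[I-]; iodine II
Why: Stork–Zhao-type Wittig reaction of the α-iodo ylide with the open hydroxy-aldehyde form of the lactol; kinetic cis-oxaphosphetane formation should put iodine cis to the C11 chain, giving the (Z)-2-iodoalkene and freeing the 8-OH.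

Step 11
Reactants: 18 (Z)-vinyl iodide
Product: 19 (12Z)-ent-labda-12,14-diene-6,7,8-triol
Conditions: tributyl(vinyl)stannane, Pd(PPh3)4 (5 mol %), CuI (10 mol %), DMF, rt, dark
Reagents that add atoms: tributyl(vinyl)stannane C=C[Sn](CCCC)(CCCC)CCCC
Why: Stille coupling proceeds with retention of alkene geometry, installing C14–C15 and thus the (12Z)-diene; free hydroxyls are tolerated.

Step 12
Reactants: 19 diene-triol
Product: 20 (5R,6S,7R,8R,9S,10R,12Z)-6,7-diacetoxy-ent-labda-12,14-dien-8-ol (target)
Conditions: Ac2O, pyridine, DMAP (cat.), CH2Cl2, 0 °C → rt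
Reagents that add atoms: acetic anhydride CC(=O)OC(C)=O
Why: DMAP-catalysed acetylation esterifies the two secondary hydroxyls (C6, C7), while the hindered tertiary 8-OH should not react at room temperature.

**Compound list**

1 | 2,2,6-trimethylcyclohexan-1-one (racemic) | CC1CCCC(C)(C)C1=O | starting material
2 | allyl chloroformate | C=CCOC(=O)Cl | starting material
3 | lithium 2,6,6-trimethylcyclohex-1-en-1-olate | [Li+].[O-]C1=C(C)CCCC1(C)C | intermediate
4 | allyl 2,6,6-trimethylcyclohex-1-en-1-yl carbonate | C=CCOC(=O)OC1=C(C)CCCC1(C)C | intermediate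
5 | (S)-2-allyl-2,6,6-trimethylcyclohexan-1-one | C=CC[C@]1(C)CCCC(C)(C)C1=O | intermediate
6 | (2E)-3-[(1S)-1,3,3-trimethyl-2-oxocyclohexyl]prop-2-en-1-yl acetate | CC(=O)OC/C=C/[C@]1(C)CCCC(C)(C)C1=O | intermediate
7 | acetoin (3-hydroxybutan-2-one, racemic) | CC(O)C(C)=O | starting material
8 | zinc bis(3-oxobutan-2-olate) | CC(=O)C(C)O[Zn]OC(C)C(C)=O | intermediate
9 | 3-{[(2E)-3-[(1S)-1,3,3-trimethyl-2-oxocyclohexyl]prop-2-en-1-yl]oxy}butan-2-one (epimer pair at the ether carbon) | CC(=O)C(C)OC/C=C/[C@]1(C)CCCC(C)(C)C1=O | intermediate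
10 | 3-hydroxy-3-methyl-4-[(1S)-1,3,3-trimethyl-2-oxocyclohexyl]hex-5-en-2-one (C8, C9 as in 12) | CC(=O)[C@](C)(O)[C@@H](C=C)[C@]1(C)CCCC(C)(C)C1=O | intermediate
11 | 3,8a-dihydroxy-3,4a,8,8-tetramethyl-4-vinyloctahydronaphthalen-2(1H)-one (C5 carbinol, either epimer) | C=C[C@@H]1[C@@](C)(O)C(=O)CC2(O)C(C)(C)CCC[C@]21C | intermediate
12 | 3-hydroxy-3,4a,8,8-tetramethyl-4-vinyl-4,4a,5,6,7,8-hexahydronaphthalen-2(3H)-one (8-OH anti, 8-CH3 and 9-vinyl syn to C10-CH3) | C=C[C@@H]1[C@@](C)(O)C(=O)C=C2C(C)(C)CCC[C@]21C | intermediate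
13 | 3,4a,8,8-tetramethyl-4-vinyl-2,3,4,4a,5,6,7,8-octahydronaphthalene-2,3-diol (7-OH syn to C10-CH3) | C=C[C@@H]1[C@@](C)(O)[C@H](O)C=C2C(C)(C)CCC[C@]21C | intermediate
14 | 6,12-bis(boryl) adduct of 13 (drawn as the di-BH2 compound) | BCC[C@@H]1[C@@](C)(O)[C@H](O)[C@@H](B)[C@@H]2C(C)(C)CCC[C@]21C | intermediate
15 | 4-(2-hydroxyethyl)-3,4a,8,8-tetramethyldecahydronaphthalene-1,2,3-triol (trans-decalin; 6-OH anti to C10-CH3) | OCC[C@@H]1[C@@](C)(O)[C@H](O)[C@@H](O)[C@@H]2C(C)(C)CCC[C@]21C | intermediate
16 | ent-6,7-dihydroxy-13,14,15,16-tetranorlabdane 12,8-lactol (anomer mixture) | OC1C[C@@H]2[C@@](C)(O1)[C@H](O)[C@@H](O)[C@@H]3C(C)(C)CCC[C@]32C | intermediate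
17 | ent-6,7-dihydroxy-13,14,15,16-tetranorlabdano-12,8-lactone | O=C1C[C@@H]2[C@@](C)(O1)[C@H](O)[C@@H](O)[C@@H]3C(C)(C)CCC[C@]32C | intermediate
18 | (12Z)-13-iodo-14,15-dinor-ent-labd-12-ene-6,7,8-triol | C/C(I)=C/C[C@@H]1[C@@](C)(O)[C@H](O)[C@@H](O)[C@@H]2C(C)(C)CCC[C@]21C | intermediate
19 | (12Z)-ent-labda-12,14-diene-6,7,8-triol | C=C/C(C)=C\C[C@@H]1[C@@](C)(O)[C@H](O)[C@@H](O)[C@@H]2C(C)(C)CCC[C@]21C | intermediate
20 | (5R,6S,7R,8R,9S,10R,12Z)-6,7-diacetoxy-ent-labda-12,14-dien-8-ol | C=C/C(C)=C\C[C@@H]1[C@@](C)(O)[C@H](OC(C)=O)[C@@H](OC(C)=O)[C@@H]2C(C)(C)CCC[C@]21C | target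

**Summary**

Total step count: 12. Longest linear sequence: 12 steps (from 1).

**Steps most likely to fail**

Step 5. The sigmatropic shift may discriminate poorly between the two faces of C9 with respect to the C10 quaternary centre, and material may be lost through self-condensation of the non-rearranging methyl-side enolate. The fallback replaces substrate control by catalyst control; it sets out from acetate 6 and returns at enone 12. Miyaura-type allylic borylation of 6 (B2pin2, Pd2(dba)3, DMSO) gives the (E)-allyl pinacolboronate F1. A chiral-diol-catalysed allylboration (3,3′-dibromo-BINOL, t-BuOH, toluene) of commercial 3,3-dimethoxybutan-2-one then forms C8–C9 through a closed chair transition state, in which the (E)-boronate gives the required 8-OH/9-vinyl relationship and the catalyst enantiomer is chosen to match C10; this gives the hydroxy ketal F2. Aqueous acid unmasks ketol 10, now isolated, and KOt-Bu/t-BuOH closes ring B to 12.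

Step 3. C–H cleavage beside the quaternary centre may be slow, with Wacker-type oxidation or branched acetate competing. The fallback sets out from allyl ketone 5 and returns at acetate 6. Ru-hydride isomerisation (RuHCl(CO)(PPh3)3, toluene, 80 °C) moves the double bond into conjugation with nothing else possible, giving the (E)-propenyl ketone F3. Its only allylic C–H bonds are those of the terminal methyl, so SeO2 (cat.)/t-BuOOH should oxidise it to the (E)-allylic alcohol F4, which Ac2O/pyridine converts into 6.

Step 10. The thermally labile iodo-ylide may decompose before it intercepts the small equilibrium amount of open hydroxy-aldehyde from the polyhydroxylated lactol, and Z-selectivity may erode. The fallback sets out from lactol 16 and returns at diene-triol 19. Still–Gennari olefination (ethyl 2-[bis(2,2,2-trifluoroethoxy)phosphoryl]propanoate, KHMDS, 18-crown-6, THF, −78 °C) gives the (Z)-α-methyl enoate F5. DIBAL-H reduces it to the (Z)-allylic alcohol F6, MnO2 oxidises only this allylic hydroxyl to the (Z)-enal F7, and Wittig methylenation (Ph3P=CH2) gives 19.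

**Further compounds**

F1 | step 5 | (E)-allyl pinacolboronate, 2-{(2E)-3-[(1S)-1,3,3-trimethyl-2-oxocyclohexyl]prop-2-en-1-yl}-4,4,5,5-tetramethyl-1,3,2-dioxaborolane | CC1(C)OB(C/C=C/[C@]2(C)CCCC(C)(C)C2=O)OC1(C)C
F2 | step 5 | hydroxy ketal, (1S)-1-(4-hydroxy-5,5-dimethoxy-4-methylhex-1-en-3-yl)-1,3,3-trimethylcyclohexan-2-one (C8, C9 as in 10) | COC(C)(OC)[C@](C)(O)[C@@H](C=C)[C@]1(C)CCCC(C)(C)C1=O
F3 | step 3 | (S)-2,2,6-trimethyl-6-[(1E)-prop-1-en-1-yl]cyclohexan-1-one | C/C=C/[C@]1(C)CCCC(C)(C)C1=O
F4 | step 3 | (S)-2-[(1E)-3-hydroxyprop-1-en-1-yl]-2,6,6-trimethylcyclohexan-1-one | OC/C=C/[C@]1(C)CCCC(C)(C)C1=O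
F5 | step 10 | ethyl (12Z)-6,7,8-trihydroxy-15-nor-ent-labd-12-en-14-oate | CCOC(=O)/C(C)=C\C[C@@H]1[C@@](C)(O)[C@H](O)[C@@H](O)[C@@H]2C(C)(C)CCC[C@]21C
F6 | step 10 | (12Z)-15-nor-ent-labd-12-ene-6,7,8,14-tetraol | OC/C(C)=C\C[C@@H]1[C@@](C)(O)[C@H](O)[C@@H](O)[C@@H]2C(C)(C)CCC[C@]21C
F7 | step 10 | (12Z)-6,7,8-trihydroxy-15-nor-ent-labd-12-en-14-al | O=C/C(C)=C\C[C@@H]1[C@@](C)(O)[C@H](O)[C@@H](O)[C@@H]2C(C)(C)CCC[C@]21C
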